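Ring A is the terminal ring with OMe ortho to its butyryl group (a1 bridge carbon, a2 OH, a3 Me, a4 OMe, a5 butyryl carbon, a6 OH). Ring B is the central butyrylphloroglucinol. Ring C is the terminal ring with OMe para to its butyryl group.
Cuts: first the CH2–ring B bond of the A–B bridge, then the CH2–ring B bond of the C–B bridge (each bridge carbon comes from formaldehyde through a Mannich base), and last the a5–C(=O) and a6–O bonds of ring A together.
Enabling feature: on ring A the a5 butyryl and the a6 hydroxyl sit on adjacent carbons and the a4 methoxy flanks the acyl-bearing carbon. This is the pattern left when butanoic acid adds across an a5≡a6 aryne polarised by a4-OMe.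
Forward, ring A: 2,4-dihydroxy-3-methylbenzaldehyde 1 is taken in six steps to silyl triflate 12, the aryne step gives ketone 16, and debenzylation followed by aminomethylation gives 18.
Forward, rings B and C: 2-methylphloroglucinol 19 gives aspidinol 21, its Mannich base 22 is joined to ring B (23) to give dimer 25, and 18 plus 25 give target 27.
No ring is built (all three benzene rings are purchased), and the target has no stereocentre, so no stereocontrol is required.

Key step: step 7

Remark: Mannich bases 18 and 22 are drawn as neutral amino phenols, although they should exist largely as ammonium phenoxide zwitterions; the chemistry is the same.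

Step 1
Reactants: 1 2,4-dihydroxy-3-methylbenzaldehyde
Product: 2 4-(benzyloxy)-2-hydroxy-3-methylbenzaldehyde
Conditions: BnBr (1.05 equiv), K2CO3 (1.1 equiv), acetone, reflux
Reagents that add atoms: benzyl bromide, BrCc1ccccc1
Why: Williamson etherification; the 2-OH is hydrogen-bonded to the aldehyde and crowded by the methyl group, so one equivalent of benzyl bromide should alkylate the free, more acidic 4-OH (future a2 oxygen).

Step 2
Reactants: 2 4-(benzyloxy)-2-hydroxy-3-methylbenzaldehyde
Product: 3 4-(benzyloxy)-2-methoxy-3-methylbenzaldehyde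
Conditions: MeI (3 equiv), K2CO3 (2 equiv), DMF, 40 °C
Reagents that add atoms: iodomethane, CI
Why: Williamson etherification in a polar aprotic solvent with excess MeI overcomes the chelate and methylates the only remaining phenol (future a4 OMe).

Step 3
Reactants: 3 4-(benzyloxy)-2-methoxy-3-methylbenzaldehyde
Product: 5 4-(benzyloxy)-2-methoxy-3-methylphenol, via aryl formate 4 (not isolated)
Conditions: mCPBA (1.3 equiv), CH2Cl2, 0 °C to rt; then K2CO3 (cat.), MeOH, N2, rt
Reagents that add atoms: 3-chloroperoxybenzoic acid, OOC(=O)c1cccc(Cl)c1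
Why: Baeyer–Villiger (Dakin-type) oxidation; the aryl group carries ortho and para oxygen donors and should migrate in preference to hydride, catalytic carbonate in methanol transesterifies the formate, and the formyl group that told the two hydroxyls apart is thereby exchanged for the oxygen that will carry the triflate.

Step 4
Reactants: 5 4-(benzyloxy)-2-methoxy-3-methylphenol
Product: 6 4-(benzyloxy)-2-methoxy-3-methylphenyl N-(propan-2-yl)carbamate
Conditions: i-PrNCO (1.5 equiv), Et3N (0.2 equiv), CH2Cl2, rt
Reagents that add atoms: isopropyl isocyanate, CC(C)N=C=O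
Why: Base-catalysed addition of a phenol to an isocyanate (carbamoylation) installs a strong metalation director that can later be removed under mild base, and it protects the oxidation-prone hydroquinone monoether.

Step 5
Reactants: 6 4-(benzyloxy)-2-methoxy-3-methylphenyl N-(propan-2-yl)carbamate
Product: 10 4-(benzyloxy)-2-methoxy-3-methyl-6-(trimethylsilyl)phenyl N-(propan-2-yl)carbamate, via N-silyl carbamate 7 (not isolated), via aryllithium 8 (not isolated), via bis-silyl carbamate 9 (not isolated)
Conditions: TBSOTf (1.1 equiv), TMEDA (1.1 equiv), Et2O, 0 °C to rt; TMEDA (2 equiv), n-BuLi (2 equiv), −78 °C; TMSCl (3.5 equiv), −78 °C to rt; aq NaHSO4 work-up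
Reagents that add atoms: chlorotrimethylsilane, C[Si](C)(C)Cl (tert-butyldimethylsilyl triflate, CC(C)(C)[Si](C)(C)OS(=O)(=O)C(F)(F)F, and n-butyllithium, [Li]CCCC, put atoms only into intermediates 7–9)
Why: Directed ortho-metalation; in situ N-silylation masks the N–H (whose deprotonation would expel isocyanate), the resulting tertiary carbamate is the strongest director on the ring and, with C2 blocked by OMe, has only C6 (future a6) as ortho site, so lithiation and TMSCl quench should place silicon there without exposing the electron-rich ring to an electrophilic halogen, and the acidic work-up removes only the N-silyl group.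

Step 6
Reactants: 10 4-(benzyloxy)-2-methoxy-3-methyl-6-(trimethylsilyl)phenyl N-(propan-2-yl)carbamate
Product: 12 4-(benzyloxy)-2-methoxy-3-methyl-6-(trimethylsilyl)phenyl trifluoromethanesulfonate, via silylphenol 11 (not isolated)
Conditions: DBU (1.5 equiv), Et2NH (1.2 equiv), MeCN, 40 °C; then PhNTf2 (1.5 equiv), rt
Reagents that add atoms: N-phenylbis(trifluoromethanesulfonimide), O=S(=O)(N(c1ccccc1)S(=O)(=O)C(F)(F)F)C(F)(F)F
Why: E1cB cleavage of the secondary carbamate (DBU removes N–H, isopropyl isocyanate leaves and Et2NH scavenges it as a urea) frees the phenoxide under conditions too mild for protodesilylation, and O-sulfonylation in the same flask gives the ortho-silylaryl triflate.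

Step 7
Reactants: 12 4-(benzyloxy)-2-methoxy-3-methyl-6-(trimethylsilyl)phenyl trifluoromethanesulfonate; 13 butanoic acid
Product: 16 1-[4-(benzyloxy)-2-hydroxy-6-methoxy-5-methylphenyl]butan-1-one, via aryne 14 (not isolated), via aryl anion 15 (not isolated)
Conditions: 13 (1.1 equiv) pre-stirred with CsF (4 equiv), THF, rt; then 12 (1.0 equiv), 125 °C, sealed tube
Reagents that add atoms: none
Why: Fluoride attacks the silicon of 12 and triflate leaves, which sets free the a5≡a6 aryne 14; caesium butanoate adds through oxygen at a6 to give aryl anion 15, whose a5 carbanion attacks the neighbouring ester carbonyl through a four-membered alkoxide, and collapse of that alkoxide breaks the acyl C–O bond, so a6–O and a5–C(=O) are both made in one operation. The closest known reaction type is the fluoride-induced intermolecular addition of carboxylic acids across arynes from ortho-silylaryl triflates (formal aryne insertion into the acid C–O bond, mechanistically an anionic ortho-Fries-type 1,3-acyl shift), which is established for aliphatic and aromatic acids in hot THF. No ring is closed in the product and no stereocentre is created. The step needs attack at a6: the inductively withdrawing a4 methoxy group distorts the aryne so that a6 has the wider internal angle and the greater electrophilicity while the charge develops at a5 beside the C–O bond, the bulk of that methoxy group (buttressed by the a3 methyl) shields a5, and the more remote a2 benzyloxy group should have only a minor influence. It also needs the acyl shift to outrun protonation of 15, which is served by a solvent without acidic hydrogens, the high temperature, neutralisation of the acid by excess CsF beforehand and only a slight excess of 13. The benzyl and methyl ethers are inert to CsF at this temperature.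

Step 8
Reactants: 16 1-[4-(benzyloxy)-2-hydroxy-6-methoxy-5-methylphenyl]butan-1-one
Product: 17 1-(2,4-dihydroxy-6-methoxy-5-methylphenyl)butan-1-one
Conditions: H2 (1 atm), 10% Pd/C, EtOAc–MeOH, rt
Reagents that add atoms: none
Why: Catalytic hydrogenolysis of the benzylic C–O bond; the chelated aryl ketone and the aryl methyl ether should survive at atmospheric pressure, and early deprotection keeps reducing conditions away from the finished trimer.

Step 9
Reactants: 17 1-(2,4-dihydroxy-6-methoxy-5-methylphenyl)butan-1-one
Product: 18 1-{3-[(dimethylamino)methyl]-2,4-dihydroxy-6-methoxy-5-methylphenyl}butan-1-one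
Conditions: 37% aq HCHO (1.3 equiv) premixed with 40% aq Me2NH (1.3 equiv), EtOH, 0 °C to rt
Reagents that add atoms: formaldehyde, C=O; dimethylamine, CNC
Why: Phenolic Mannich reaction; a1 is the only unsubstituted ring position and lies between two hydroxyl groups, and the premixed excess reagent at low temperature should suppress methylene-bridged self-dimerisation.

Step 10
Reactants: 19 2-methylphloroglucinol (2-methylbenzene-1,3,5-triol)
Product: 20 1-(2,4,6-trihydroxy-3-methylphenyl)butan-1-one
Conditions: PrCOCl (1.1 equiv), AlCl3 (3.5 equiv), CH2Cl2–PhNO2, 0 to 45 °C; aq HCl work-up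
Reagents that add atoms: butanoyl chloride, CCCC(=O)Cl
Why: Friedel–Crafts C-acylation; the two free positions of 19 are equivalent by symmetry and the first acyl group deactivates the ring towards a second one.

Step 11
Reactants: 20 1-(2,4,6-trihydroxy-3-methylphenyl)butan-1-one
Product: 21 aspidinol, 1-(2,6-dihydroxy-4-methoxy-3-methylphenyl)butan-1-one
Conditions: Me2SO4 (1.0 equiv), K2CO3 (1.0 equiv), acetone, rt to 40 °C
Reagents that add atoms: dimethyl sulfate, COS(=O)(=O)OC
Why: Selective Williamson-type O-methylation; the 4-OH para to the ketone is the most acidic hydroxyl and the only one that cannot hydrogen-bond to the carbonyl group, so one equivalent of base and alkylating agent should react there first.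

Step 12
Reactants: 21 aspidinol
Product: 22 1-{3-[(dimethylamino)methyl]-2,6-dihydroxy-4-methoxy-5-methylphenyl}butan-1-one
Conditions: 37% aq HCHO (1.3 equiv) premixed with 40% aq Me2NH (1.3 equiv), EtOH, 0 °C to rt
Reagents that add atoms: formaldehyde, C=O; dimethylamine, CNC
Why: Phenolic Mannich reaction at the single free ring position of aspidinol, which is ortho to a hydroxyl group as later quinone methide formation requires.

Step 13
Reactants: 22 1-{3-[(dimethylamino)methyl]-2,6-dihydroxy-4-methoxy-5-methylphenyl}butan-1-one; 23 1-(2,4,6-trihydroxyphenyl)butan-1-one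
Product: 25 1-[3-[(3-butanoyl-2,4-dihydroxy-6-methoxy-5-methylphenyl)methyl]-2,4,6-trihydroxyphenyl]butan-1-one, via ortho-quinone methide 24 (not isolated)
Conditions: 22 (1 equiv), 23 (3 equiv), AcOH (1 equiv), 1,4-dioxane, 100 °C, N2
Reagents that add atoms: none
Why: Thermal loss of dimethylamine from the Mannich base gives ortho-quinone methide 24, which is C-alkylated in a Michael-type addition by the phloroglucinol ring of 23; the two free positions of 23 are equivalent, its threefold excess keeps a second alkylation statistically small, and AcOH binds the released amine so that the medium stays non-basic.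

Step 14
Reactants: 18 1-{3-[(dimethylamino)methyl]-2,4-dihydroxy-6-methoxy-5-methylphenyl}butan-1-one; 25 ring B–ring C dimer
Product: 27 1-[3-[(3-butanoyl-2,6-dihydroxy-4-methoxy-5-methylphenyl)methyl]-5-[(3-butanoyl-2,4-dihydroxy-6-methoxy-5-methylphenyl)methyl]-2,4,6-trihydroxyphenyl]butan-1-one, via ortho-quinone methide 26 (not isolated)
Conditions: 18 (1.1 equiv), 25 (1 equiv), AcOH (1.1 equiv), 1,4-dioxane, 100 °C, N2
Reagents that add atoms: none
Why: Mannich base to ortho-quinone methide to Michael-type C-alkylation as in step 13; 25 has one unsubstituted ring carbon (on ring B) and 26 has none, so only the A–B bridge can form by C–C bonding, and the acetic acid buffer should suppress base-induced retro-Michael exchange of the bridge already in place.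

Compound list
1 | 2,4-dihydroxy-3-methylbenzaldehyde | O=Cc1ccc(O)c(C)c1O | starting material
2 | 4-(benzyloxy)-2-hydroxy-3-methylbenzaldehyde | O=Cc1ccc(OCc2ccccc2)c(C)c1O | intermediate
3 | 4-(benzyloxy)-2-methoxy-3-methylbenzaldehyde | O=Cc1ccc(OCc2ccccc2)c(C)c1OC | intermediate
4 | 4-(benzyloxy)-2-methoxy-3-methylphenyl formate (not isolated) | O=COc1ccc(OCc2ccccc2)c(C)c1OC | intermediate
5 | 4-(benzyloxy)-2-methoxy-3-methylphenol | Oc1ccc(OCc2ccccc2)c(C)c1OC | intermediate
6 | 4-(benzyloxy)-2-methoxy-3-methylphenyl N-(propan-2-yl)carbamate | CC(C)NC(=O)Oc1ccc(OCc2ccccc2)c(C)c1OC | intermediate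
7 | 4-(benzyloxy)-2-methoxy-3-methylphenyl N-(tert-butyldimethylsilyl)-N-(propan-2-yl)carbamate (not isolated) | CC(C)N(C(=O)Oc1ccc(OCc2ccccc2)c(C)c1OC)[Si](C)(C)C(C)(C)C | intermediate
8 | 6-lithio derivative of 7 (not isolated) | CC(C)N(C(=O)Oc1c([Li])cc(OCc2ccccc2)c(C)c1OC)[Si](C)(C)C(C)(C)C | intermediate
9 | 4-(benzyloxy)-2-methoxy-3-methyl-6-(trimethylsilyl)phenyl N-(tert-butyldimethylsilyl)-N-(propan-2-yl)carbamate (not isolated) | CC(C)N(C(=O)Oc1c([Si](C)(C)C)cc(OCc2ccccc2)c(C)c1OC)[Si](C)(C)C(C)(C)C | intermediate
10 | 4-(benzyloxy)-2-methoxy-3-methyl-6-(trimethylsilyl)phenyl N-(propan-2-yl)carbamate | CC(C)NC(=O)Oc1c([Si](C)(C)C)cc(OCc2ccccc2)c(C)c1OC | intermediate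
11 | 4-(benzyloxy)-2-methoxy-3-methyl-6-(trimethylsilyl)phenol, present as its DBU salt (not isolated) | COc1c(C)c(OCc2ccccc2)cc([Si](C)(C)C)c1O | intermediate
12 | 4-(benzyloxy)-2-methoxy-3-methyl-6-(trimethylsilyl)phenyl trifluoromethanesulfonate | COc1c(C)c(OCc2ccccc2)cc([Si](C)(C)C)c1OS(=O)(=O)C(F)(F)F | intermediate
13 | butanoic acid | CCCC(=O)O | starting material
14 | 5-(benzyloxy)-3-methoxy-4-methyl-1,2-didehydrobenzene, the a5≡a6 aryne (not isolated) | COC1=C(C)C(OCc2ccccc2)=CC#C1 | intermediate
15 | caesium 4-(benzyloxy)-2-(butanoyloxy)-6-methoxy-5-methylphenide, anion at a5 (not isolated) | CCCC(=O)Oc1cc(OCc2ccccc2)c(C)c(OC)[c-]1.[Cs+] | intermediate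
16 | 1-[4-(benzyloxy)-2-hydroxy-6-methoxy-5-methylphenyl]butan-1-one | CCCC(=O)c1c(O)cc(OCc2ccccc2)c(C)c1OC | intermediate
17 | 1-(2,4-dihydroxy-6-methoxy-5-methylphenyl)butan-1-one | CCCC(=O)c1c(O)cc(O)c(C)c1OC | intermediate
18 | 1-{3-[(dimethylamino)methyl]-2,4-dihydroxy-6-methoxy-5-methylphenyl}butan-1-one | CCCC(=O)c1c(O)c(CN(C)C)c(O)c(C)c1OC | intermediate
19 | 2-methylphloroglucinol (2-methylbenzene-1,3,5-triol) | Cc1c(O)cc(O)cc1O | starting material
20 | 1-(2,4,6-trihydroxy-3-methylphenyl)butan-1-one | CCCC(=O)c1c(O)cc(O)c(C)c1O | intermediate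
21 | aspidinol, 1-(2,6-dihydroxy-4-methoxy-3-methylphenyl)butan-1-one | CCCC(=O)c1c(O)cc(OC)c(C)c1O | intermediate
22 | 1-{3-[(dimethylamino)methyl]-2,6-dihydroxy-4-methoxy-5-methylphenyl}butan-1-one | CCCC(=O)c1c(O)c(CN(C)C)c(OC)c(C)c1O | intermediate
23 | 1-(2,4,6-trihydroxyphenyl)butan-1-one | CCCC(=O)c1c(O)cc(O)cc1O | starting material
24 | 2-butanoyl-3-hydroxy-5-methoxy-4-methyl-6-methylidenecyclohexa-2,4-dien-1-one (not isolated) | C=C1C(=O)C(C(=O)CCC)=C(O)C(C)=C1OC | intermediate
25 | 1-[3-[(3-butanoyl-2,4-dihydroxy-6-methoxy-5-methylphenyl)methyl]-2,4,6-trihydroxyphenyl]butan-1-one | CCCC(=O)c1c(O)cc(O)c(Cc2c(O)c(C(=O)CCC)c(O)c(C)c2OC)c1O | intermediate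
26 | 4-butanoyl-5-hydroxy-3-methoxy-2-methyl-6-methylidenecyclohexa-2,4-dien-1-one (not isolated) | C=C1C(=O)C(C)=C(OC)C(C(=O)CCC)=C1O | intermediate
27 | 1-[3-[(3-butanoyl-2,6-dihydroxy-4-methoxy-5-methylphenyl)methyl]-5-[(3-butanoyl-2,4-dihydroxy-6-methoxy-5-methylphenyl)methyl]-2,4,6-trihydroxyphenyl]butan-1-one (CNP0171986.0) | CCCC(=O)c1c(O)c(Cc2c(O)c(C)c(OC)c(C(=O)CCC)c2O)c(O)c(Cc2c(O)c(C(=O)CCC)c(O)c(C)c2OC)c1O | target

Total step count: 14
Longest linear sequence: 10 steps (steps 1–9, then step 14); the second branch has 5 steps (steps 10–13, then step 14).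

Steps most likely to fail

Step 7. The aryl anion may be protonated before the 1,3-acyl shift, by hydrogen difluoride, by residual acid or by the α-hydrogens of its own ester, so that the reaction stops at O-arylation. The product phenoxide may also be arylated by a second aryne. The fallback uses no aryne and relies on chelation-controlled protection of an acylphloroglucinol; it sets out from 20 and comes back at 17.
- BnBr (2.1 equiv) with K2CO3 in DMF should etherify the 4-OH and the less hindered 6-OH. The 2-OH, wedged between ketone and methyl group and chelated, stays free, which gives 1-[4,6-bis(benzyloxy)-2-hydroxy-3-methylphenyl]butan-1-one F1.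
- Forcing methylation (MeI, K2CO3, DMF, 60 °C) gives 1-[4,6-bis(benzyloxy)-2-methoxy-3-methylphenyl]butan-1-one F2.
- Hydrogenolysis of both benzyl ethers (H2, Pd/C, EtOAc–MeOH) gives 17.

Step 14. Capture of the quinone methide at the crowded last free position of ring B may be slower than its self-reaction. Prolonged heating may also open the existing C–B bridge by retro-Michael cleavage and scramble the terminal rings. The fallback exchanges the roles of the partners; it sets out from 25 and comes back at 27.
- Aminomethylation of 25 (HCHO, Me2NH, EtOH, 0 °C to rt) at its only free ring carbon gives 1-[3-[(3-butanoyl-2,4-dihydroxy-6-methoxy-5-methylphenyl)methyl]-5-[(dimethylamino)methyl]-2,4,6-trihydroxyphenyl]butan-1-one F3.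
- Heating F3 with 17 (1.5 equiv, the excess recoverable) in dioxane–AcOH releases 4-butanoyl-2-[(3-butanoyl-2,4-dihydroxy-6-methoxy-5-methylphenyl)methyl]-3,5-dihydroxy-6-methylidenecyclohexa-2,4-dien-1-one F4.
- F4 is trapped by the small, unhindered a1 position of 17, which lies between two hydroxyl groups, to give 27.

Step 5. Deprotonation at the benzylic CH2 of the benzyl ether may compete with ring lithiation. Incomplete N-silylation may lead to loss of isocyanate under n-BuLi. The fallback replaces deprotonation by halogen–metal exchange; it sets out from 5 and comes back at 12.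
- Amine-mediated ortho-bromination (NBS, i-Pr2NH cat., CH2Cl2, 0 °C) gives 4-(benzyloxy)-6-bromo-2-methoxy-3-methylphenol F5. The hydrogen-bonded phenol is the dominant donor and should steer bromine next to the hydroxyl group.
- Hexamethyldisilazane in refluxing THF gives [4-(benzyloxy)-6-bromo-2-methoxy-3-methylphenoxy]trimethylsilane F6.
- n-BuLi at −78 °C effects bromine–lithium exchange, far faster than any deprotonation. A 1,3 O-to-C silyl shift (retro-Brook rearrangement) then gives lithium 4-(benzyloxy)-2-methoxy-3-methyl-6-(trimethylsilyl)phenoxide F7.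
- Tf2O at −78 °C converts F7 into 12.

Further compounds
F1 | step 7 | 1-[4,6-bis(benzyloxy)-2-hydroxy-3-methylphenyl]butan-1-one | CCCC(=O)c1c(O)c(C)c(OCc2ccccc2)cc1OCc1ccccc1
F2 | step 7 | 1-[4,6-bis(benzyloxy)-2-methoxy-3-methylphenyl]butan-1-one | CCCC(=O)c1c(OC)c(C)c(OCc2ccccc2)cc1OCc1ccccc1
F3 | step 14 | 1-[3-[(3-butanoyl-2,4-dihydroxy-6-methoxy-5-methylphenyl)methyl]-5-[(dimethylamino)methyl]-2,4,6-trihydroxyphenyl]butan-1-one | CCCC(=O)c1c(O)c(CN(C)C)c(O)c(Cc2c(O)c(C(=O)CCC)c(O)c(C)c2OC)c1O
F4 | step 14 | 4-butanoyl-2-[(3-butanoyl-2,4-dihydroxy-6-methoxy-5-methylphenyl)methyl]-3,5-dihydroxy-6-methylidenecyclohexa-2,4-dien-1-one | C=C1C(=O)C(Cc2c(O)c(C(=O)CCC)c(O)c(C)c2OC)=C(O)C(C(=O)CCC)=C1O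
F5 | step 5 | 4-(benzyloxy)-6-bromo-2-methoxy-3-methylphenol | COc1c(C)c(OCc2ccccc2)cc(Br)c1O
F6 | step 5 | [4-(benzyloxy)-6-bromo-2-methoxy-3-methylphenoxy]trimethylsilane | COc1c(C)c(OCc2ccccc2)cc(Br)c1O[Si](C)(C)C
F7 | step 5 | lithium 4-(benzyloxy)-2-methoxy-3-methyl-6-(trimethylsilyl)phenoxide | COc1c(C)c(OCc2ccccc2)cc([Si](C)(C)C)c1[O-].[Li+]
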